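A rising curve tempts one to read its last doubling as a promise of a plateau, yet a rise shows nothing of what happens to target afterwards. The decision is whether the south-west flask, charged with 0.050 M of solid substrate, may stand unwatched to 15 h.

| flask | solid substrate | remark | time |
|---|---|---|---|
| south-west | 0.050 M | the very flask that is asked about, followed so far |  |
| east | 0.025 M | run made earlier |  |
| flask | 0.050 M |  | 15 h |

- south-west (time / h: target / %): 1.33: 2; 2.00: 2; 2.50: 2; 3.00: 6; 4.00: 11; 5.00: 24
- east (time / h: target / %): 1.33: 3; 2.00: 1; 2.50: 3; 3.00: 1; 4.00: 4; 5.00: 4; 6.00: 2

(standard deviation of a reading: 2 percentage points)

1. time up to 15 h at which target stands highest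
2. the amount of target, in percent of the solid substrate charged, at that time

- solid, in amounts per volume of the solution: solid substrate
- at the start none of the solid substrate is in solution

In the south-west run target climbs from 6% of the charge at 3.00 h to 24% at 5.00 h, so the doubling time, the hours target needs to double during the rise, reads 1.00 h, subject to the scatter of 2 percentage points. The east run, at half the charge, stays within 4% up to 6.00 h, so this clock belongs to the south-west flask. From its last reading, 2.06 doublings fill the charge, at about 7.06 h. The time remaining after that reading holds 10.0 doubling times, more than the filling needs. My reckoning therefore takes about 7.06 h as the hour at which unbroken doubling would meet the charge; this is an estimate and no bound on the peak, for a slowing rise fills later, and the south-west readings end at 5.00 h with target still rising and show no loss of it. The decision is to keep the charge but sample the south-west flask every 0.500 h from 5.00 h on, rather than wait for 15 h.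

The forecast gives 97% at 15 h, in its words “I therefore expect a plateau near full conversion”.

    starting material + 2 target → 3 target (k = 163 /M²/min)
    starting material → target (k = 5.39 × 10⁻⁴ /min)
    target → over-reaction product (k = 0.00795 /min)
    starting material ⇌ dormant form (K = 0.770, k = 0.0116 /min)
    solid substrate ⇌ starting material, rate k5*(cs5 - [starting material]) while solid is left; crystals form when [starting material] > cs5 (solubility = 48.0 mM, k = 0.0382 /min)

The south-west flask tops out at 46.0% of the charge at 5.81 h, earlier than the fill time, and the clock run on from the last reading gives 42.1% at that moment. The solid substrate has 100% of its dissolution behind it by 3.00 h, and the autocatalytic step reaches half its turnover at 5.20 h, with starting material down to 4.21% at the peak. Target then passes to over-reaction product with a half-life of 1.5 h, short against 15 h, standing at 30.8% at 7.50 h and 1.22% at 15.0 h.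

The clock was read at 0.050 M and the east run at 0.025 M did not follow it, so for the neighbour flask with 0.085 M of solid substrate it is a trial figure: lent unchanged, it counts 15.0 doubling times in 15 h, more than the 5.64 that lift 2% to the whole charge, and this count says nothing of any loss of target. Computed, it peaks at 59.7% and ends with 0.481% target and 98.9% over-reaction product.

(The readings were computed for an exercise; the scatter is artificial.)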